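**Retrosynthetic overview**
- Endgame: the 15-ketone / 1-OAc / 6-CHO precursor gives the target by a final Luche reduction. Ring D (bicyclo[3.2.1]octane) comes from a 5-exo vinyl-radical closure of a C8 α-bromoacryloyl group onto C12=C13.
- Ring A and the spiro 7,20-lactone come from one ring-expanding semipinacol step: a 1-(oxiranyl)cyclopentanol becomes the cyclohexanone as C5 shifts from C1 to C10. This creates quaternary C10, the C1 ketone and the C20–O bond.
- The carbinol comes from a ring-C alkenylmagnesium reagent plus an (S)-cyclopentanone.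
- Ring C comes from an organocatalytic Diels–Alder reaction (butadiene + methyl 4-oxobutenoate), with C20 added by alkyne homologation. The cyclopentanone comes from 3-methylcyclopentenone (conjugate methylation, asymmetric hydroxymethylation).
- Ring order: C, then A (5→6 expansion) together with the lactone, then D.

Assumption: atom labels C1–C20 follow ent-kaurane numbering of the target; one-carbon reagents (MeMgBr, formaldehyde, Ohira–Bestmann reagent) are treated as reagents, and 1, 5, 6 and 18 are the starting materials.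

**Route**

Step 1
Reactants: 1 3-methylcyclopent-2-en-1-one
Product: 2 trimethyl[(3,3-dimethylcyclopent-1-en-1-yl)oxy]silane
Conditions: MeMgBr, CuBr·SMe2 (5 mol %), TMSCl, HMPA, THF, −78 °C; Et3N quench
Reagents that add atoms: methylmagnesium bromide, C[Mg]Br; chlorotrimethylsilane, C[Si](C)(C)Cl
Why: Cu-catalysed conjugate addition with in situ O-silylation gives the regiodefined enol silane (gem-dimethyl C4; no stereocentre).

Step 2
Reactants: 2 trimethyl[(3,3-dimethylcyclopent-1-en-1-yl)oxy]silane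
Product: 3 (2S)-2-(hydroxymethyl)-3,3-dimethylcyclopentan-1-one
Conditions: aq. HCHO, Sc(OTf)3 (10 mol %), chiral 6,6′-bis(1-hydroxy-2,2-dimethylpropyl)-2,2′-bipyridine (12 mol %, the antipode that gives the S ketol), DME/H2O 9:1, −20 °C
Reagents that add atoms: formaldehyde, C=O
Why: Chiral Sc(III)-catalysed aqueous Mukaiyama aldol (hydroxymethylation); the catalyst selects the enol-silane face and sets C5 (S).

Step 3
Reactants: 3 (2S)-2-(hydroxymethyl)-3,3-dimethylcyclopentan-1-one
Product: 4 (2S)-2-{[(tert-butyldimethylsilyl)oxy]methyl}-3,3-dimethylcyclopentan-1-one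
Conditions: TBSCl, imidazole, DMF, 0 °C
Reagents that add atoms: tert-butyldimethylsilyl chloride, CC(C)(C)[Si](C)(C)Cl
Why: Standard silyl ether formation under weakly basic conditions that leave the α-stereocentre untouched.

Step 4
Reactants: 5 buta-1,3-diene; 6 methyl (2E)-4-oxobut-2-enoate
Product: 7 methyl (1R,6R)-6-formylcyclohex-3-ene-1-carboxylate
Conditions: (5R)-5-benzyl-2,2,3-trimethylimidazolidin-4-one·HCl (10 mol %), MeCN/H2O 95:5, excess 5, sealed tube, 0 → 23 °C
Reagents that add atoms: none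
Why: Iminium-catalysed Diels–Alder; the benzyl group shields one face of the (E)-iminium, giving the trans (1R,6R) adduct, whose C6 becomes C9 (C1 = C8 is erased later).

Step 5
Reactants: 7 methyl (1R,6R)-6-formylcyclohex-3-ene-1-carboxylate
Product: 8 methyl (1R,6R)-6-ethynylcyclohex-3-ene-1-carboxylate
Conditions: dimethyl (1-diazo-2-oxopropyl)phosphonate, K2CO3, MeOH, 0 → 23 °C
Reagents that add atoms: dimethyl (1-diazo-2-oxopropyl)phosphonate, CC(=O)C(=[N+]=[N-])P(=O)(OC)OC
Why: Ohira–Bestmann homologation adds C20; the trans isomer necessarily keeps the C9 configuration because the ester-bearing C8 does not epimerise.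

Step 6
Reactants: 8 methyl (1R,6R)-6-ethynylcyclohex-3-ene-1-carboxylate
Product: 10 methyl (1R,6R)-6-(1-iodoethenyl)cyclohex-3-ene-1-carboxylate, via iodoalkenylborane 9 (not isolated)
Conditions: B-iodo-9-BBN, pentane/CH2Cl2, −20 → 0 °C; then AcOH, 0 °C
Reagents that add atoms: B-iodo-9-borabicyclo[3.3.1]nonane, IB1C2CCCC1CCC2
Why: Syn haloboration of the terminal alkyne (B terminal, I internal) followed by protodeboronation gives the Markovnikov 2-iodoalkene; the ring alkene and ester are untouched.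

Step 7
Reactants: 10 methyl (1R,6R)-6-(1-iodoethenyl)cyclohex-3-ene-1-carboxylate; 4 (2S)-2-{[(tert-butyldimethylsilyl)oxy]methyl}-3,3-dimethylcyclopentan-1-one
Product: 12 methyl (1R,6R)-6-{1-[(1S,2S)-2-{[(tert-butyldimethylsilyl)oxy]methyl}-1-hydroxy-3,3-dimethylcyclopentyl]ethenyl}cyclohex-3-ene-1-carboxylate, via alkenylmagnesium chloride 11 (not isolated)
Conditions: i-PrMgCl·LiCl, THF, −20 °C; then 4, LaCl3·2LiCl, −40 → −10 °C; cold NH4Cl quench
Reagents that add atoms: none
Why: Iodine–magnesium exchange then La-promoted 1,2-addition; the alkenyl group adds anti to the CH2OTBS arm, setting the (transient) C1 carbinol cis to C6.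

Step 8
Reactants: 12 tertiary allylic alcohol (name as in step 7)
Product: 15 spiro keto lactone (1-ketone; 6-OTBS; 7,20-δ-lactone trans-fused to the cyclohex-12-ene ring C), via epoxy alcohol 13 (not isolated), via hydroxy ketone ester 14 (not isolated)
Conditions: VO(Oi-Pr)3 (10 mol %), t-BuOOH (decane), 4 Å MS, CH2Cl2, 0 °C; then HFIP, 40 °C
Reagents that add atoms: tert-butyl hydroperoxide, CC(C)(C)OO
Why: Proposed new method: a one-flask vanadium(V) relay. The V–OOt-Bu alkoxide of the tertiary alcohol delivers oxygen to C10=C20 syn to C1–O–V through the A(1,2)-minimised transition state (small C2 arm in the alkene plane, C5 arm out of plane, attack anti to C8 of ring C). In HFIP the V-bound epoxy alkoxide ionises at tertiary C10–O and the antiperiplanar C1–C5 bond migrates (5→6 ring expansion, inversion at C10, retention at C5). The released C20 alkoxide then lactonises onto the C7 ester with loss of MeOH. Closest known chemistry: VO(acac)2/t-BuOOH directed epoxidation of allylic alcohols and, as a separate step, Lewis-acid semipinacol ring expansion of 1-oxiranylcycloalkanols.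

Step 9
Reactants: 15 spiro keto lactone
Product: 16 spiro hydroxy lactone (1-OH cis to C20)
Conditions: NaBH4, MeOH/THF, −20 → 0 °C
Reagents that add atoms: none
Why: Borohydride reduction; axial attack on the face anti to the axial C10–C20 arm gives the equatorial 1-OH (C1 as in the target), and the lactone is not reduced.

Step 10
Reactants: 16 spiro hydroxy lactone
Product: 17 1,6-bis-TBS spiro lactone
Conditions: TBSOTf, 2,6-lutidine, CH2Cl2, 0 °C
Reagents that add atoms: tert-butyldimethylsilyl triflate, CC(C)(C)[Si](C)(C)OS(=O)(=O)C(F)(F)F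
Why: Silylation of the hindered secondary alcohol so that only the lactone α-H (C8) is acidic in the next step.

Step 11
Reactants: 17 1,6-bis-TBS spiro lactone; 18 2,3-dibromopropanoyl chloride
Product: 21 C8-(2-bromoacryloyl) cis-fused spiro lactone, via lithium enolate 19 (not isolated), via dibromo keto lactone 20 (not isolated)
Conditions: LDA, THF, −78 °C; inverse addition to 18, −78 °C; then Et3N, 0 °C
Reagents that add atoms: none
Why: Claisen-type C-acylation of the lactone enolate then E2 loss of HBr; the acyl chloride enters on the enolate face syn to 9-H (opposite both ring bonds at C9), giving the cis ring fusion and C8 as in the target.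

Step 12
Reactants: 21 C8-(2-bromoacryloyl) cis-fused spiro lactone
Product: 22 1,6-bis-TBS 15-oxo-16-methylene bicyclo[3.2.1]octane lactone
Conditions: Bu3SnH (syringe pump), AIBN (cat.), PhH, 80 °C
Reagents that add atoms: none
Why: Stork-type 5-exo-trig vinyl-radical cyclisation onto C13 of the ring alkene (C12 radical reduced by stannane); the bridged geometry dictates C13 and leaves the exocyclic methylene in place.

Step 13
Reactants: 22 1,6-bis-TBS 15-oxo enone lactone
Product: 23 1,6-diol 15-oxo enone lactone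
Conditions: HF·pyridine, THF/pyridine, 0 → 23 °C
Reagents that add atoms: none
Why: Fluoride-driven Si–O cleavage removes both silyl ethers without touching the lactone or enone.

Step 14
Reactants: 23 1,6-diol 15-oxo enone lactone
Product: 24 1-hydroxy 6-aldehyde 15-oxo enone lactone
Conditions: TEMPO (10 mol %), PhI(OAc)2, CH2Cl2, 23 °C
Reagents that add atoms: none
Why: Oxoammonium (TEMPO/BAIB) oxidation is selective for the primary C6 alcohol over the hindered, non-activated secondary 1-OH.

Step 15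
Reactants: 24 1-hydroxy 6-aldehyde 15-oxo enone lactone
Product: 25 1-acetoxy 6-aldehyde 15-oxo enone lactone
Conditions: Ac2O, pyridine, DMAP (cat.), CH2Cl2, 0 → 23 °C
Reagents that add atoms: acetic anhydride, CC(=O)OC(C)=O
Why: Standard acylation of the only free hydroxyl; the C5–CHO centre is the equatorial, thermodynamically preferred epimer.

Step 16
Reactants: 25 1-acetoxy 6-aldehyde 15-oxo enone lactone
Product: 28 target CNP0117386.1, via dimethyl acetal enone 26 (not isolated), via dimethyl acetal allylic alcohol 27 (not isolated)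
Conditions: CeCl3·7H2O, HC(OMe)3, MeOH, 23 °C; then NaBH4, −78 °C; then 1 M HCl, THF, 0 °C
Reagents that add atoms: none
Why: Gemal–Luche protocol; Ce(III)-catalysed acetalisation masks the aldehyde, Luche 1,2-reduction from the exo face (C14/C7 side) gives the endo 15-OH of the target, and acid work-up restores the aldehyde.

**Compound list**
1 | 3-methylcyclopent-2-en-1-one | CC1=CC(=O)CC1 | starting material
2 | trimethyl[(3,3-dimethylcyclopent-1-en-1-yl)oxy]silane | CC1(C)C=C(O[Si](C)(C)C)CC1 | intermediate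
3 | (2S)-2-(hydroxymethyl)-3,3-dimethylcyclopentan-1-one | O=C1CCC(C)(C)[C@H]1CO | intermediate
4 | (2S)-2-{[(tert-butyldimethylsilyl)oxy]methyl}-3,3-dimethylcyclopentan-1-one | O=C1CCC(C)(C)[C@H]1CO[Si](C)(C)C(C)(C)C | intermediate
5 | buta-1,3-diene | C=CC=C | starting material
6 | methyl (2E)-4-oxobut-2-enoate | COC(=O)/C=C/C=O | starting material
7 | methyl (1R,6R)-6-formylcyclohex-3-ene-1-carboxylate (trans) | COC(=O)[C@@H]1CC=CC[C@H]1C=O | intermediate
8 | methyl (1R,6R)-6-ethynylcyclohex-3-ene-1-carboxylate | COC(=O)[C@@H]1CC=CC[C@H]1C#C | intermediate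
9 | methyl (1R,6R)-6-[(Z)-2-(9-borabicyclo[3.3.1]nonan-9-yl)-1-iodoethenyl]cyclohex-3-ene-1-carboxylate | COC(=O)[C@@H]1CC=CC[C@H]1C(/I)=C/B2C3CCCC2CCC3 | intermediate
10 | methyl (1R,6R)-6-(1-iodoethenyl)cyclohex-3-ene-1-carboxylate | COC(=O)[C@@H]1CC=CC[C@H]1C(I)=C | intermediate
11 | alkenylmagnesium chloride from 10 (MgCl in place of I) | COC(=O)[C@@H]1CC=CC[C@H]1C(=C)[Mg]Cl | intermediate
12 | methyl (1R,6R)-6-{1-[(1S,2S)-2-{[(tert-butyldimethylsilyl)oxy]methyl}-1-hydroxy-3,3-dimethylcyclopentyl]ethenyl}cyclohex-3-ene-1-carboxylate | COC(=O)[C@@H]1CC=CC[C@H]1C(=C)[C@]2(O)CCC(C)(C)[C@H]2CO[Si](C)(C)C(C)(C)C | intermediate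
13 | 10,20-epoxide of 12 (oxirane oxygen on the C10 face anti to C8) | COC(=O)[C@@H]1CC=CC[C@H]1[C@@]3(CO3)[C@]2(O)CCC(C)(C)[C@H]2CO[Si](C)(C)C(C)(C)C | intermediate
14 | methyl trans-6-[1-(hydroxymethyl)-3,3-dimethyl-6-oxo-2-(TBSO-methyl)cyclohexyl]cyclohex-3-ene-1-carboxylate; C5, C9, C10 as in 28 | COC(=O)[C@@H]1CC=CC[C@H]1[C@]2(CO)C(=O)CCC(C)(C)[C@H]2CO[Si](C)(C)C(C)(C)C | intermediate
15 | spiro keto lactone: A-ring 1-ketone, 6-OTBS, 7,20-lactone trans-fused to cyclohex-12-ene ring C (8-H anti to 9-H); C5, C9, C10 as in 28 | O=C1OC[C@]2(C(=O)CCC(C)(C)[C@H]2CO[Si](C)(C)C(C)(C)C)[C@@H]3CC=CC[C@@H]13 | intermediate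
16 | 1-alcohol of 15 (1-OH cis to C20, as in 28) | O=C1OC[C@]2([C@@H](O)CCC(C)(C)[C@H]2CO[Si](C)(C)C(C)(C)C)[C@@H]3CC=CC[C@@H]13 | intermediate
17 | 1,6-bis-TBS ether of 16 | O=C1OC[C@]2([C@@H](O[Si](C)(C)C(C)(C)C)CCC(C)(C)[C@H]2CO[Si](C)(C)C(C)(C)C)[C@@H]3CC=CC[C@@H]13 | intermediate
18 | 2,3-dibromopropanoyl chloride | O=C(Cl)C(Br)CBr | starting material
19 | lithium enolate of 17 (C7–OLi, C7=C8) | [Li]OC1=C2CC=CC[C@H]2[C@]3(CO1)[C@@H](O[Si](C)(C)C(C)(C)C)CCC(C)(C)[C@H]3CO[Si](C)(C)C(C)(C)C | intermediate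
20 | C8-(2,3-dibromopropanoyl) derivative of 17, acyl cis to 9-H, CHBr epimers | O=C1OC[C@]2([C@@H](O[Si](C)(C)C(C)(C)C)CCC(C)(C)[C@H]2CO[Si](C)(C)C(C)(C)C)[C@@H]3CC=CC[C@]13C(=O)C(Br)CBr | intermediate
21 | C8-(2-bromoacryloyl) derivative of 17 (cis-fused lactone, C8 as in 28) | O=C1OC[C@]2([C@@H](O[Si](C)(C)C(C)(C)C)CCC(C)(C)[C@H]2CO[Si](C)(C)C(C)(C)C)[C@@H]3CC=CC[C@]13C(=O)C(Br)=C | intermediate
22 | 1,6-bis-O-TBS 15-oxo-16-methylene bicyclo[3.2.1]octane spiro lactone (target skeleton; 1-OTBS, 6-CH2OTBS, 15-C=O) | C=C1[C@@H]2CC[C@@H]3[C@](C2)(C(=O)OC[C@]32[C@@H](O[Si](C)(C)C(C)(C)C)CCC(C)(C)[C@H]2CO[Si](C)(C)C(C)(C)C)C1=O | intermediate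
23 | 1,6-diol of 22 | C=C1[C@@H]2CC[C@@H]3[C@](C2)(C(=O)OC[C@]32[C@@H](O)CCC(C)(C)[C@H]2CO)C1=O | intermediate
24 | 1-hydroxy 6-aldehyde 15-ketone | C=C1[C@@H]2CC[C@@H]3[C@](C2)(C(=O)OC[C@]32[C@@H](O)CCC(C)(C)[C@H]2C=O)C1=O | intermediate
25 | 1-acetoxy 6-aldehyde 15-ketone (15-oxo analogue of the target) | C=C1[C@@H]2CC[C@@H]3[C@](C2)(C(=O)OC[C@]32[C@@H](OC(C)=O)CCC(C)(C)[C@H]2C=O)C1=O | intermediate
26 | 6-dimethyl acetal of 25 | C=C1[C@@H]2CC[C@@H]3[C@](C2)(C(=O)OC[C@]32[C@@H](OC(C)=O)CCC(C)(C)[C@H]2C(OC)OC)C1=O | intermediate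
27 | 15-alcohol (endo OH) of 26 | C=C1[C@@H]2CC[C@@H]3[C@](C2)(C(=O)OC[C@]32[C@@H](OC(C)=O)CCC(C)(C)[C@H]2C(OC)OC)[C@@H]1O | intermediate
28 | CNP0117386.1 | C=C1[C@@H]2CC[C@@H]3[C@](C2)(C(=O)OC[C@]32[C@@H](OC(C)=O)CCC(C)(C)[C@H]2C=O)[C@@H]1O | target

**Totals**
Total steps: 16. Longest linear sequence: 13 (steps 1–3 or 4–6, then 7–16).

**Three steps most likely to fail**

Step 8 (the proposed new vanadium relay). The cascade may stop at the epoxide, or the ester carbonyl may trap C10. The fallback uses known chemistry only and gives up the one-flask relay for the classical staged sequence. It sets out from 12: VO(acac)2/t-BuOOH in benzene gives the epoxy alcohol 13, which is isolated. Stoichiometric BF3·OEt2 in CH2Cl2 at −78 °C then effects the semipinacol ring expansion to 14, and p-TsOH (cat.) in warm benzene closes the lactone, returning to the route at 15. No compound outside the list is made (F0).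

Step 7 (1,2-addition of a hindered alkenylmagnesium to an enolisable β-silyloxy ketone in the presence of a methyl ester). The fallback masks the ester as a carboxylate and uses an organocerium. It sets out from 10: LiOH hydrolysis gives (1R,6R)-6-(1-iodoethenyl)cyclohex-3-ene-1-carboxylic acid F1. Deprotonation (n-BuLi), iodine–lithium exchange (t-BuLi, −78 °C), transmetalation with CeCl3 and addition to 4 give the hydroxy acid F2. TMSCHN2 esterification returns to the route at 12.

Step 11 (C-acylation of a hindered lactone enolate with an acid chloride that can itself lose HBr). The fallback replaces acylation by an aldol/oxidation pair. It sets out from 17: the LDA enolate is added to 2-bromoacrolein to give the C8 aldol adduct F3 (C15 epimers, same cis fusion). Dess–Martin oxidation returns to the route at 21.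

Further compounds
F1 | step 7 | (1R,6R)-6-(1-iodoethenyl)cyclohex-3-ene-1-carboxylic acid | OC(=O)[C@@H]1CC=CC[C@H]1C(I)=C
F2 | step 7 | (1R,6R)-6-{1-[(1S,2S)-2-{[(tert-butyldimethylsilyl)oxy]methyl}-1-hydroxy-3,3-dimethylcyclopentyl]ethenyl}cyclohex-3-ene-1-carboxylic acid | OC(=O)[C@@H]1CC=CC[C@H]1C(=C)[C@]2(O)CCC(C)(C)[C@H]2CO[Si](C)(C)C(C)(C)C
F0 | step 8 | none | none
F3 | step 11 | C8-(2-bromo-1-hydroxyprop-2-en-1-yl) derivative of 17 (C15 epimers) | O=C1OC[C@]2([C@@H](O[Si](C)(C)C(C)(C)C)CCC(C)(C)[C@H]2CO[Si](C)(C)C(C)(C)C)[C@@H]3CC=CC[C@]13C(O)C(Br)=C
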